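**Plan**

Numbering is terpenoid-style: decalin C1–C10, C17 on C8, C18/C19 on C4, C20 on C10, chain C11–C16, then the butenolide. The target is a cis-fused decalin (H5 and CH3-20 syn).
Retrosynthesis cuts C12–C13 (sp3–sp2 Suzuki–Miyaura), C15=C16 (Horner–Wadsworth–Emmons), C8–C17 (methyl coupling on an enol triflate), and then C9–C10, which is made as one edge of a cyclopropane C9–C10–C1 by a carbene at C9.
Enabling feature: C10 is quaternary, syn to H5 and flanked by the methylene C1, so it is the substituted end of the C10=C1 alkene of (R)-α-ionone. C9 lies between C8 and C11, which can be a ketone and an ester and so carry a diazo group. The strained edge C9–C1 is afterwards cut reductively, which leaves C9–C10.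
Forward: ring A is bought; ring B closes at C9–C10 in step 4; the cyclopropane is opened, C17 and C12 are added; the iodo-dienyl butenolide is built separately and joined last.
Stereochemistry: C5 comes from (R)-α-ionone. C10 comes from delivery of the tethered carbene to the alkene face that carries the C5 side chain (cis fusion). 13E comes from trans-hydroalumination/iodination and a stereoretentive coupling; 15E from the olefination.

Key step: step 4

Assumption: (R)-(+)-α-ionone of high enantiomeric purity (the natural enantiomer) and 4-(bromomethyl)furan-2(5H)-one are treated as purchasable.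

**Route**

Step 1
Reactants: 1 (R)-α-ionone
Product: 2 4-[(1R)-2,6,6-trimethylcyclohex-2-en-1-yl]butan-2-one
Conditions: H2 (5 atm), [(Ph3P)CuH]6 (3 mol %), benzene, rt
Reagents that add atoms: none
Why: copper hydride catalysed conjugate reduction puts hydrogen only on the enone C=C, so the isolated trisubstituted ring alkene (future C10=C1) and the allylic stereocentre C5 should stay untouched.

Step 2
Reactants: 2 4-[(1R)-2,6,6-trimethylcyclohex-2-en-1-yl]butan-2-one
Product: 3 methyl 3-oxo-5-[(1R)-2,6,6-trimethylcyclohex-2-en-1-yl]pentanoate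
Conditions: NaH (2.2 equiv), (MeO)2CO, THF, reflux; then aq. HCl
Reagents that add atoms: dimethyl carbonate COC(=O)OC
Why: Claisen-type carbomethoxylation of a methyl ketone at its methyl carbon (the future C9) is pulled to completion by the β-keto ester enolate, and C5 is not acidic.

Step 3
Reactants: 3 methyl 3-oxo-5-[(1R)-2,6,6-trimethylcyclohex-2-en-1-yl]pentanoate
Product: 4 methyl 2-diazo-3-oxo-5-[(1R)-2,6,6-trimethylcyclohex-2-en-1-yl]pentanoate
Conditions: 4-acetamidobenzenesulfonyl azide, Et3N, MeCN, 0 °C to rt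
Reagents that add atoms: 4-acetamidobenzenesulfonyl azide CC(=O)Nc1ccc(cc1)S(=O)(=O)N=[N+]=[N-]
Why: Regitz diazo transfer to the active methylene between ketone and ester.

Step 4
Reactants: 4 methyl 2-diazo-3-oxo-5-[(1R)-2,6,6-trimethylcyclohex-2-en-1-yl]pentanoate
Product: 5 tricyclic cyclopropyl keto ester (C9 bonded to C10 and C1; ring B cis-fused to ring A)
Conditions: Cu(C11H14NO)2 [bis(N-tert-butylsalicylaldiminato)copper] (5 mol %), toluene, 110 °C, slow addition at high dilution
Reagents that add atoms: none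
Why: loss of N2 at copper gives an electrophilic acceptor/acceptor carbenoid at C9, which adds in one asynchronous [2+1] event across the C10=C1 alkene. The closest known reaction type is the copper- or rhodium-catalysed intramolecular cyclopropanation of α-diazo β-keto esters onto tethered cycloalkenes to give bicyclo[4.1.0]heptan-2-ones. Ring B closes in the six-membered mode through the new C9–C10 bond (C9–C8–C7–C6–C5–C10), and the three-membered ring closes through C9–C1. C10 and C1 are set by C5: the side chain, held pseudoaxial by allylic strain with the C10 methyl, can only reach the alkene face it stands on, so C9 ends syn to C6 (cis fusion, CH3-20 syn to H5), and C9 is fixed by the ring constraints. The step needs cyclopropanation to win over insertion into the tertiary allylic C5–H and over Wolff rearrangement; a copper carbenoid, which inserts poorly into C–H bonds, and slow addition should secure this.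

Step 5
Reactants: 5 tricyclic cyclopropyl keto ester
Product: 7 methyl (4aR,8aS)-5,5,8a-trimethyl-2-oxodecahydronaphthalene-1-carboxylate, via lithium enolate 6 (not isolated)
Conditions: Li (2.2 equiv), NH3/THF, −78 °C; then NH4Cl
Reagents that add atoms: none
Why: dissolving-metal cleavage of an α-keto cyclopropane breaks the edge that overlaps with the ketone π system, here C9–C1 (external to ring B and giving the less substituted carbanion), so C1 becomes a methylene, C9–C10 and the cis fusion stay, and the β-keto ester enolate resists further reduction.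

Step 6
Reactants: 7 methyl (4aR,8aS)-5,5,8a-trimethyl-2-oxodecahydronaphthalene-1-carboxylate
Product: 8 methyl (4aR,8aS)-5,5,8a-trimethyl-2-{[(trifluoromethyl)sulfonyl]oxy}-3,4,4a,5,6,7,8,8a-octahydronaphthalene-1-carboxylate
Conditions: NaH, PhNTf2, THF, 0 °C to rt; dilute HCl work-up
Reagents that add atoms: N-phenylbis(trifluoromethanesulfonimide) O=S(=O)(N(c1ccccc1)S(=O)(=O)C(F)(F)F)C(F)(F)F
Why: O-triflation of the only possible enolate of the β-keto ester (C8=C9, between the two carbonyls).

Step 7
Reactants: 8 enol triflate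
Product: 9 methyl (4aR,8aS)-2,5,5,8a-tetramethyl-3,4,4a,5,6,7,8,8a-octahydronaphthalene-1-carboxylate
Conditions: MeMgBr, Fe(acac)3 (5 mol %), THF/NMP, −30 °C
Reagents that add atoms: methylmagnesium bromide C[Mg]Br
Why: iron-catalysed Kumada-type coupling of a β-keto ester enol triflate with MeMgBr is faster than attack on the hindered ester and fixes the tetrasubstituted C8=C9 alkene with C17 in place.

Step 8
Reactants: 9 methyl ester
Product: 10 [(4aR,8aS)-2,5,5,8a-tetramethyl-3,4,4a,5,6,7,8,8a-octahydronaphthalen-1-yl]methanol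
Conditions: i-Bu2AlH (2.5 equiv), CH2Cl2, −78 to 0 °C
Reagents that add atoms: none
Why: hydride reduction of the conjugated ester to the allylic alcohol; no other reducible group is present.

Step 9
Reactants: 10 allylic alcohol
Product: 11 (4aR,8aS)-2,5,5,8a-tetramethyl-3,4,4a,5,6,7,8,8a-octahydronaphthalene-1-carbaldehyde
Conditions: MnO2 (excess), CH2Cl2, rt
Reagents that add atoms: none
Why: allylic alcohol oxidation, which should stop at the enal (C9 carries no hydrogen).

Step 10
Reactants: 11 enal
Product: 12 (4aR,8aS)-1-ethenyl-2,5,5,8a-tetramethyl-3,4,4a,5,6,7,8,8a-octahydronaphthalene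
Conditions: Ph3PCH3Br, KOt-Bu, THF, 0 °C to rt
Reagents that add atoms: methyltriphenylphosphonium bromide C[P+](c1ccccc1)(c1ccccc1)c1ccccc1.[Br-]
Why: Wittig methylenation, precedented for the equally hindered β-cyclocitral, adds C12 and gives the 1,3-diene.

Step 11
Reactants: 13 but-2-yne-1,4-diol
Product: 14 4-[(tert-butyldimethylsilyl)oxy]but-2-yn-1-ol
Conditions: NaH (1.0 equiv), TBSCl (1.0 equiv), THF, 0 °C to rt
Reagents that add atoms: tert-butyldimethylsilyl chloride CC(C)(C)[Si](C)(C)Cl
Why: monosilylation of a symmetric diol through its monosodium alkoxide.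

Step 12
Reactants: 14 4-[(tert-butyldimethylsilyl)oxy]but-2-yn-1-ol
Product: 16 (2Z)-4-[(tert-butyldimethylsilyl)oxy]-3-iodobut-2-en-1-ol, via cyclic sodium alkenylalanate 15 (not isolated)
Conditions: NaAlH2(OCH2CH2OMe)2, THF, 0 °C; then I2, THF, −78 °C
Reagents that add atoms: iodine II
Why: hydroxyl-directed trans-hydroalumination of the propargylic alcohol (H to C2, Al to C3 in a five-membered alanate) and iodinolysis with retention give the Z-iodide with iodine cis to CH2OH, while low temperature should keep the β-silyloxy alanate from eliminating to the allenol.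

Step 13
Reactants: 16 (2Z)-iodo allylic alcohol
Product: 17 (2Z)-4-[(tert-butyldimethylsilyl)oxy]-3-iodobut-2-enal
Conditions: MnO2 (excess), CH2Cl2, rt, dark
Reagents that add atoms: none
Why: MnO2 oxidation of the allylic alcohol to the Z-β-iodo enal, as known for (Z)-3-iodobut-2-en-1-ol, should leave the silyl ether and the alkene geometry intact.

Step 14
Reactants: 18 4-(bromomethyl)furan-2(5H)-one
Product: 19 diethyl [(5-oxo-2,5-dihydrofuran-3-yl)methyl]phosphonate
Conditions: P(OEt)3, neat, 110 °C
Reagents that add atoms: triethyl phosphite CCOP(OCC)OCC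
Why: Michaelis–Arbuzov reaction of the allylic bromide.

Step 15
Reactants: 17 (2Z)-iodo enal; 19 phosphonate
Product: 20 4-[(1E,3Z)-5-[(tert-butyldimethylsilyl)oxy]-4-iodopenta-1,3-dien-1-yl]furan-2(5H)-one
Conditions: LiN(SiMe3)2 (1.0 equiv), THF, −78 to 0 °C
Reagents that add atoms: none
Why: vinylogous Horner–Wadsworth–Emmons olefination (the lactone analogue of the 3-methyl-4-phosphonocrotonate reagent) at the aldehyde should form C15=C16 as the E isomer and spare the vinyl iodide at low temperature.

Step 16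
Reactants: 12 diene; 20 iodo-dienyl butenolide
Product: 22 4-[(1E,3E)-4-{[(tert-butyldimethylsilyl)oxy]methyl}-6-[(4aR,8aS)-2,5,5,8a-tetramethyl-3,4,4a,5,6,7,8,8a-octahydronaphthalen-1-yl]hexa-1,3-dien-1-yl]furan-2(5H)-one, via B-alkyl-9-BBN borane 21 (not isolated)
Conditions: 9-BBN, THF, rt; then 20, Pd(dppf)Cl2 (5 mol %), AsPh3, aq. K3PO4 (3 M), DMF, rt
Reagents that add atoms: none
Why: anti-Markovnikov hydroboration of the terminal vinyl group only, then B-alkyl Suzuki–Miyaura coupling with retention at the alkenyl iodide, joins C12 to C13 with C12 cis to C15 (13E).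

Step 17
Reactants: 22 silyl ether
Product: 23 4-[(1E,3E)-4-(hydroxymethyl)-6-[(4aR,8aS)-2,5,5,8a-tetramethyl-3,4,4a,5,6,7,8,8a-octahydronaphthalen-1-yl]hexa-1,3-dien-1-yl]furan-2(5H)-one
Conditions: HF·pyridine, pyridine/THF, 0 °C
Reagents that add atoms: none
Why: fluoride cleavage of the primary allylic silyl ether under buffered, non-basic conditions that the trienyl butenolide should tolerate.

**Compound list**

1 | (R)-α-ionone, (3E)-4-[(1R)-2,6,6-trimethylcyclohex-2-en-1-yl]but-3-en-2-one | CC(=O)/C=C/[C@H]1C(C)=CCCC1(C)C | starting material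
2 | 4-[(1R)-2,6,6-trimethylcyclohex-2-en-1-yl]butan-2-one | CC(=O)CC[C@H]1C(C)=CCCC1(C)C | intermediate
3 | methyl 3-oxo-5-[(1R)-2,6,6-trimethylcyclohex-2-en-1-yl]pentanoate | COC(=O)CC(=O)CC[C@H]1C(C)=CCCC1(C)C | intermediate
4 | methyl 2-diazo-3-oxo-5-[(1R)-2,6,6-trimethylcyclohex-2-en-1-yl]pentanoate | COC(=O)C(=[N+]=[N-])C(=O)CC[C@H]1C(C)=CCCC1(C)C | intermediate
5 | tricyclic cyclopropyl keto ester: cis-fused 8-oxo decalin in which C9 (bearing CO2Me) is also bonded to C1; C2, C5 and C8 on one face of the cyclopropane, H1, CH3-20 and CO2Me on the other | COC(=O)[C@]12C(=O)CC[C@@H]3C(C)(C)CC[C@H]1[C@]23C | intermediate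
6 | lithium enolate of 7 | [Li+].[O-]C1=C(C(=O)OC)[C@@]2(C)CCCC(C)(C)[C@H]2CC1 | intermediate (not isolated)
7 | methyl (4aR,8aS)-5,5,8a-trimethyl-2-oxodecahydronaphthalene-1-carboxylate (cis-fused; ester-bearing carbon epimerisable and unassigned, in equilibrium with the enol) | O=C1C(C(=O)OC)[C@@]2(C)CCCC(C)(C)[C@H]2CC1 | intermediate
8 | methyl (4aR,8aS)-5,5,8a-trimethyl-2-{[(trifluoromethyl)sulfonyl]oxy}-3,4,4a,5,6,7,8,8a-octahydronaphthalene-1-carboxylate | O=S(=O)(OC1=C(C(=O)OC)[C@@]2(C)CCCC(C)(C)[C@H]2CC1)C(F)(F)F | intermediate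
9 | methyl (4aR,8aS)-2,5,5,8a-tetramethyl-3,4,4a,5,6,7,8,8a-octahydronaphthalene-1-carboxylate | CC1=C(C(=O)OC)[C@@]2(C)CCCC(C)(C)[C@H]2CC1 | intermediate
10 | [(4aR,8aS)-2,5,5,8a-tetramethyl-3,4,4a,5,6,7,8,8a-octahydronaphthalen-1-yl]methanol | CC1=C(CO)[C@@]2(C)CCCC(C)(C)[C@H]2CC1 | intermediate
11 | (4aR,8aS)-2,5,5,8a-tetramethyl-3,4,4a,5,6,7,8,8a-octahydronaphthalene-1-carbaldehyde | CC1=C(C=O)[C@@]2(C)CCCC(C)(C)[C@H]2CC1 | intermediate
12 | (4aR,8aS)-1-ethenyl-2,5,5,8a-tetramethyl-3,4,4a,5,6,7,8,8a-octahydronaphthalene | CC1=C(C=C)[C@@]2(C)CCCC(C)(C)[C@H]2CC1 | intermediate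
13 | but-2-yne-1,4-diol | OCC#CCO | starting material
14 | 4-[(tert-butyldimethylsilyl)oxy]but-2-yn-1-ol | CC(C)(C)[Si](C)(C)OCC#CCO | intermediate
15 | cyclic sodium alkenylalanate (five-membered O–Al–C3=C2–C1 ring, two 2-methoxyethoxy groups on Al) | [Na+].COCCO[Al-]1(OCCOC)OCC=C1CO[Si](C)(C)C(C)(C)C | intermediate (not isolated)
16 | (2Z)-4-[(tert-butyldimethylsilyl)oxy]-3-iodobut-2-en-1-ol | I/C(=C\CO)CO[Si](C)(C)C(C)(C)C | intermediate
17 | (2Z)-4-[(tert-butyldimethylsilyl)oxy]-3-iodobut-2-enal | I/C(=C\C=O)CO[Si](C)(C)C(C)(C)C | intermediate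
18 | 4-(bromomethyl)furan-2(5H)-one | BrCC1=CC(=O)OC1 | starting material
19 | diethyl [(5-oxo-2,5-dihydrofuran-3-yl)methyl]phosphonate | CCOP(=O)(OCC)CC1=CC(=O)OC1 | intermediate
20 | 4-[(1E,3Z)-5-[(tert-butyldimethylsilyl)oxy]-4-iodopenta-1,3-dien-1-yl]furan-2(5H)-one | I/C(=C\C=C\C1=CC(=O)OC1)CO[Si](C)(C)C(C)(C)C | intermediate
21 | 9-{2-[(4aR,8aS)-2,5,5,8a-tetramethyl-3,4,4a,5,6,7,8,8a-octahydronaphthalen-1-yl]ethyl}-9-borabicyclo[3.3.1]nonane | CC1=C(CCB3C4CCCC3CCC4)[C@@]2(C)CCCC(C)(C)[C@H]2CC1 | intermediate (not isolated)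
22 | 4-[(1E,3E)-4-{[(tert-butyldimethylsilyl)oxy]methyl}-6-[(4aR,8aS)-2,5,5,8a-tetramethyl-3,4,4a,5,6,7,8,8a-octahydronaphthalen-1-yl]hexa-1,3-dien-1-yl]furan-2(5H)-one | CC1=C(CC/C(=C\C=C\C3=CC(=O)OC3)CO[Si](C)(C)C(C)(C)C)[C@@]2(C)CCCC(C)(C)[C@H]2CC1 | intermediate
23 | 4-[(1E,3E)-4-(hydroxymethyl)-6-[(4aR,8aS)-2,5,5,8a-tetramethyl-3,4,4a,5,6,7,8,8a-octahydronaphthalen-1-yl]hexa-1,3-dien-1-yl]furan-2(5H)-one | CC1=C(CC/C(=C\C=C\C2=CC(=O)OC2)CO)[C@@]2(C)CCCC(C)(C)[C@H]2CC1 | target

**Step count and risks**

Total steps: 17. Longest linear sequence: 12 (steps 1–10, 16, 17). The side branches are steps 11–13 and 15 (four steps) and step 14.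

Most likely to fail:

1. Step 4. The carbenoid may insert into the tertiary allylic C5–H (five-membered ring) or fail to add to the hindered trisubstituted alkene, since two adjacent fully substituted carbons must form. The fallback closes the same bond by an ionic route and sets out from 3. Allylic oxidation at C2 (CrO3, 3,5-dimethylpyrazole, CH2Cl2, −20 °C) would give the enone methyl 3-oxo-5-[(1R)-2,6,6-trimethyl-4-oxocyclohex-2-en-1-yl]pentanoate F1. Catalytic Cs2CO3 in MeCN should then form C9–C10 by intramolecular Michael addition of the β-keto ester to the enone carbon C10 from the face of the tether; this base is too weak to epimerise C5. The expected product is the cis-fused methyl (4aR,8aS)-5,5,8a-trimethyl-2,7-dioxodecahydronaphthalene-1-carboxylate F2, whose ring fusion would have to be confirmed. Ketalisation of the unhindered, non-enolised ring A ketone (HSCH2CH2SH, BF3·OEt2) to the 1,3-dithiolane of the C7 ketone of the diketo ester (naphthalene numbering) F3 and desulfurisation with Raney Ni return to 7.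

2. Step 5. Electron transfer may cleave the wrong cyclopropane edge (C9–C10, towards the tertiary centre and a seven-membered ring) or reduce the ester further. The fallback sets out from 5 and replaces reduction by nucleophilic opening. Thiophenolate (PhSH, Cs2CO3, DMF) should attack C1, the only cyclopropane carbon open to backside attack, to give methyl (4aR,8R,8aS)-5,5,8a-trimethyl-2-oxo-8-(phenylsulfanyl)decahydronaphthalene-1-carboxylate F4. Desulfurisation with Raney Ni returns to 7.

3. Step 16. Transmetalation of the alkylborane may be slow, or the aqueous base may open or isomerise the trienyl butenolide of 20 before coupling. The fallback puts the butenolide on after the union. It sets out from 12 (hydroborated to 21 as before), which is coupled under the same palladium conditions with the simple iodide 16 to give (2E)-3-{[(tert-butyldimethylsilyl)oxy]methyl}-5-[(4aR,8aS)-2,5,5,8a-tetramethyl-3,4,4a,5,6,7,8,8a-octahydronaphthalen-1-yl]pent-2-en-1-ol F5. MnO2 oxidation gives (2E)-3-{[(tert-butyldimethylsilyl)oxy]methyl}-5-[(4aR,8aS)-2,5,5,8a-tetramethyl-3,4,4a,5,6,7,8,8a-octahydronaphthalen-1-yl]pent-2-enal F6, and olefination with 19 (LiN(SiMe3)2, THF, −78 °C) returns to 22.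

Further compounds
F1 | step 4 | methyl 3-oxo-5-[(1R)-2,6,6-trimethyl-4-oxocyclohex-2-en-1-yl]pentanoate | COC(=O)CC(=O)CC[C@H]1C(C)=CC(=O)CC1(C)C
F2 | step 4 | methyl (4aR,8aS)-5,5,8a-trimethyl-2,7-dioxodecahydronaphthalene-1-carboxylate | O=C1C(C(=O)OC)[C@@]2(C)CC(=O)CC(C)(C)[C@H]2CC1
F3 | step 4 | 1,3-dithiolane of the C7 ketone of the diketo ester (naphthalene numbering) | O=C1C(C(=O)OC)[C@@]2(C)CC3(SCCS3)CC(C)(C)[C@H]2CC1
F4 | step 5 | methyl (4aR,8R,8aS)-5,5,8a-trimethyl-2-oxo-8-(phenylsulfanyl)decahydronaphthalene-1-carboxylate | O=C1C(C(=O)OC)[C@@]2(C)[C@H](Sc3ccccc3)CCC(C)(C)[C@H]2CC1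
F5 | step 16 | (2E)-3-{[(tert-butyldimethylsilyl)oxy]methyl}-5-[(4aR,8aS)-2,5,5,8a-tetramethyl-3,4,4a,5,6,7,8,8a-octahydronaphthalen-1-yl]pent-2-en-1-ol | CC1=C(CC/C(=C\CO)CO[Si](C)(C)C(C)(C)C)[C@@]2(C)CCCC(C)(C)[C@H]2CC1
F6 | step 16 | (2E)-3-{[(tert-butyldimethylsilyl)oxy]methyl}-5-[(4aR,8aS)-2,5,5,8a-tetramethyl-3,4,4a,5,6,7,8,8a-octahydronaphthalen-1-yl]pent-2-enal | CC1=C(CC/C(=C\C=O)CO[Si](C)(C)C(C)(C)C)[C@@]2(C)CCCC(C)(C)[C@H]2CC1
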